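(The earlier runs and the new flask stem from a simulated flask on assumed constants, and the scatter is random.)

How much target can oak's flask hold at its best, when is that, and when does it first pass the level asked, given that target is being lost while it forms?

the same everywhere: gas phase 72 mM (held)

| charge | substrate | remark | time |
|---|---|---|---|
| oak | 2 M | the very flask that is asked about, followed so far |  |
| birch | 3 M | run made earlier |  |
| flask | 2.0 M |  | 15 d |

| run | time / d | target / % | substrate / % |
|---|---|---|---|
| oak | 0.104 | 25.2 | 74.3 |
| oak | 0.167 | 37.1 | 61.7 |
| oak | 0.333 | 52.9 | 40.3 |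
| oak | 0.500 | 54.1 | 31.6 |
| oak | 1.04 | 38.3 | 19.7 |
| oak | 1.67 | 23.6 | 11.2 |
| oak | 3.00 | 7.1 | 3.2 |
| birch | 0.104 | 18.5 | 81.5 |
| birch | 0.208 | 33.7 | 66.0 |
| birch | 0.500 | 50.9 | 39.4 |
| birch | 1.04 | 42.3 | 24.6 |
| birch | 2.50 | 14.8 | 6.9 |
| birch | 5.00 | 2.3 | 0.2 |
| birch | 10.0 | 0 | 0.9 |

(readings scatter by 0.3 percentage points)

- the best time, 15 d at the latest, for target
- the amount of target, in percent of the substrate charged, at that time
- the first time at which target reaches 27%, in the same percent, in d

- at the start none of the gas phase is in solution

Late in the oak run target and substrate fall together, their ratio R reading 2.11 at 1.67 d and 2.22 at 3.00 d, so I treat substrate and target there as a pre-equilibrium and reckon with the pair, target plus substrate, which is what the ratio leaves free to fall: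

λ = ln(34.8% / 10.3%) / (3.00 d − 1.67 d) = 0.915 /d

This λ, the drain constant, the fractional loss of the pair per unit time once the ratio holds, is what I carry, and the pair is what to watch on a repeat.

In a version with no drain, and with R kept at its reading at 1.67 d, the pair keeps the whole charge and target stands at the share f:

f = R/(1 + R) = 67.8%

With the ratio in place at once and λ at full strength from the start, target at 0.416 d, midway between the readings at 0.333 d and 0.500 d, is

f·exp(−λt) = 46.3%

The oak flask lies between these two versions, because at 0.500 d its pair still reads 85.7%, more than the 63.3% that full λ leaves. I commit to a peak near 0.416 d, a little above the 54.1% read at 0.500 d, and to a first passage between the readings at 0.104 d and 0.167 d.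

The forecast gives 0.44 d, 54.5% and 0.113 d, on the ground “I read the answer from the oak curve”.

The simulation gives 0.415 d, 54.4% and 0.111 d. At 0.415 d the oak flask holds 10.5% over-reacted product, while full λ from the start would have taken 31.6% of the charge from the pair, so the flask has lost a third of that.

    gas phase ⇌ dissolved gas, rate k1*(csat - [dissolved gas]) (kL = 0.00100 /s)
    substrate + dissolved gas ⇌ target (K = 37.6 /M, k = 0.00487 /M/s)
    dissolved gas + target → over-reacted product (k = 2.45 × 10⁻⁴ /M/s)
    dissolved gas → decomposed reagent (k = 2.82 × 10⁻⁵ /s)
    dissolved gas ⇌ dormant form (K = 12.0, k = 4.20 × 10⁻⁵ /s)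

For the same charge read at 4.0 d, λ carries the pair from 10.3% at 3.00 d to 4.12%. The computed flask holds 1.07% substrate and 2.63% target, together 3.70%, less than λ gave.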